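**Plan**
- Numbering used: ring B (bromocyclohexane) C1 bears the side chain, C3 the Br, C4 the methyl carbinol; ring A C1 = C(CH3)OH, C2 = CHOH, C3 bears the allyl chain, C4 the isopropenyl group.
- Cuts: ring A C3–CH2 (enolate allylation joining two C10 halves); the vinylidene carbon is traced back to an ester carbon on ring B C1; ring B, stripped of Br and CH3, is cut at C1–C2 and C4–C5 into a glutarate and an acrylate.
- Enabling feature: ring B C4 and the exocyclic carbon on C1 are 1,5-related carbonyl-level carbons, and without Br the ring has a mirror plane through C1 and C4, so a three-carbon plus three-carbon Michael–Dieckmann annulation builds it with no stereochemical burden.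
- Forward order: ring B is annulated (step 1), desymmetrised, brominated, methylated and turned into a 2-substituted allylic bromide; ring A is made from (S)-carvone as an α-hydroxy ketone; the halves are joined by alkylation, then reduction and desilylation.
- Stereochemistry, ring B: one enantiotopic-group-selective deprotonation, relayed by axial bromination (C3) and anti (Felkin–Anh) methyl addition (C4); C1 by thermodynamic epimerisation α to the ester.
- Stereochemistry, ring A: C4 from (S)-carvone; C1 by Weitz–Scheffer epoxidation trans to isopropenyl; C3 by trans-selective alkylation; C2 by hydroxyl-directed reduction.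

Key step: step 1

Assumption: the sense of induction in step 3 is taken by analogy with 4-tert-butylcyclohexanone for this amide; if it proved opposite, the (S,S)-amide would be used.

Step 1
Reactants: 1 di-tert-butyl pentanedioate; 2 methyl acrylate
Product: 4 di-tert-butyl 4-oxocyclohexane-1,3-dicarboxylate, via Michael adduct triester enolate 3 (not isolated)
Conditions: LiN(iPr)2 (1.05 equiv), THF, −78 °C; 2 (1.0 equiv, slow addition), −78 to 25 °C; aq. NH4Cl
Reagents that add atoms: none
Why: The lithium enolate of one tert-butyl ester terminus of 1 adds 1,4 to 2 (Michael addition), proton transfer moves the charge to the carbon α to the second tert-butyl ester, and this carbon acylates the methyl ester in a Dieckmann condensation (6-exo-trig, enolexo closure) to give the stable β-keto ester enolate; the closest known reaction type is the tandem Michael–Dieckmann annulation of ester enolates with acrylates. The six-membered ring is thus assembled from two three-carbon units, ring B C1–C2 in the Michael step and C4–C5 in the Dieckmann step, with the acrylate α-carbon becoming C3 and the ester carbon on C1 becoming the later vinylidene carbon. No lasting stereocenter is formed (both ring CH centres are epimerisable and one is removed in step 2), which is intended, because the product leads to an achiral, mirror-symmetric keto ester. The selectivities needed are mono-addition to 2, which slow addition of one equivalent to the preformed enolate at low temperature should secure, and acylation of the methyl ester only, which the poor electrophilicity of tert-butyl esters should secure.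

Step 2
Reactants: 4 di-tert-butyl 4-oxocyclohexane-1,3-dicarboxylate
Product: 5 methyl 4-oxocyclohexane-1-carboxylate
Conditions: HCl, MeOH, 65 °C; then 1 M aq. HCl, 25 °C
Reagents that add atoms: methanol CO
Why: Acidolysis of both tert-butyl esters, decarboxylation of the β-keto acid and Fischer esterification of the remaining acid should give the achiral keto ester, which has no stereocenter.

Step 3
Reactants: 5 methyl 4-oxocyclohexane-1-carboxylate
Product: 6 methyl (1S)-4-[(trimethylsilyl)oxy]cyclohex-3-ene-1-carboxylate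
Conditions: lithium (R,R)-bis(1-phenylethyl)amide (1.1 equiv), LiCl, Me3SiCl (internal quench), THF, −100 to −78 °C
Reagents that add atoms: chlorotrimethylsilane C[Si](C)(C)Cl
Why: Enantiotopic-group-selective deprotonation of a 4-substituted cyclohexanone by a chiral lithium amide with internal silyl quench is a precedented desymmetrisation that should make C1 stereogenic (S), the ketone α-CH2 being deprotonated faster than the hindered ester α-CH.

Step 4
Reactants: 6 methyl (1S)-4-[(trimethylsilyl)oxy]cyclohex-3-ene-1-carboxylate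
Product: 7 methyl (1S,3R)-3-bromo-4-oxocyclohexane-1-carboxylate
Conditions: N-bromosuccinimide, THF, −78 °C; crude product used at once
Reagents that add atoms: N-bromosuccinimide O=C1CCC(=O)N1Br
Why: Electrophilic bromination of the silyl enol ether should proceed by axial attack on the half-chair to give mainly the trans (axial) bromo ketone, so that C3 (R) now carries the absolute information.

Step 5
Reactants: 7 methyl (1S,3R)-3-bromo-4-oxocyclohexane-1-carboxylate
Product: 9 methyl (1S,3R,4S)-3-bromo-4-methyl-4-[(triethylsilyl)oxy]cyclohexane-1-carboxylate, via bromomagnesium alkoxide 8 (not isolated)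
Conditions: MeMgBr, CH2Cl2/Et2O, −78 °C; then Et3SiOTf, −78 to 0 °C; chromatography
Reagents that add atoms: methylmagnesium bromide C[Mg]Br; triethylsilyl trifluoromethanesulfonate CC[Si](CC)(CC)OS(=O)(=O)C(F)(F)F
Why: Grignard addition to the α-bromo ketone anti to the C–Br bond (Felkin–Anh/Cornforth control) should set C4 with oxygen cis to bromine, the alkoxide is trapped as the silyl ether, and the minor all-cis diastereomer that any equatorial bromide would give is removed here because after step 6 it would be the enantiomer of 10.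

Step 6
Reactants: 9 methyl (1S,3R,4S)-3-bromo-4-methyl-4-[(triethylsilyl)oxy]cyclohexane-1-carboxylate
Product: 10 methyl (1R,3R,4S)-3-bromo-4-methyl-4-[(triethylsilyl)oxy]cyclohexane-1-carboxylate
Conditions: NaOMe (0.3 equiv), MeOH, 25 °C
Reagents that add atoms: none
Why: Base-catalysed epimerisation α to the ester should move CO2Me from the axial to the equatorial position, giving the thermodynamic isomer with ester, bromine and methyl all equatorial (C1 now R).

Step 7
Reactants: 10 methyl (1R,3R,4S)-3-bromo-4-methyl-4-[(triethylsilyl)oxy]cyclohexane-1-carboxylate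
Product: 12 {[(1S,2R,4R)-2-bromo-1-methyl-4-[3-(trimethylsilyl)prop-1-en-2-yl]cyclohexyl]oxy}triethylsilane, via bis(silylmethyl) carbinol 11 (not isolated)
Conditions: Me3SiCH2MgCl (4 equiv), CeCl3, THF, −78 to 25 °C; aq. NH4Cl; then SiO2, CH2Cl2, 25 °C
Reagents that add atoms: (trimethylsilyl)methylmagnesium chloride C[Si](C)(C)C[Mg]Cl
Why: Double addition of the non-basic organocerium reagent to the ester followed by Peterson elimination is the standard ester-to-2-substituted-allylsilane conversion, and the ring C1 configuration is retained and no longer epimerisable.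

Step 8
Reactants: 12 {[(1S,2R,4R)-2-bromo-1-methyl-4-[3-(trimethylsilyl)prop-1-en-2-yl]cyclohexyl]oxy}triethylsilane
Product: 13 {[(1S,2R,4R)-2-bromo-4-(3-bromoprop-1-en-2-yl)-1-methylcyclohexyl]oxy}triethylsilane
Conditions: N-bromosuccinimide, propylene oxide, CH2Cl2, −78 °C
Reagents that add atoms: N-bromosuccinimide O=C1CCC(=O)N1Br
Why: Electrophilic bromodesilylation (SE2′) of the allylsilane should give the allylic bromide, the allylic shift being degenerate for this 2-substituted allyl unit.

Step 9
Reactants: 14 (S)-carvone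
Product: 15 (1S,4S,6S)-1-methyl-4-(prop-1-en-2-yl)-7-oxabicyclo[4.1.0]heptan-2-one
Conditions: H2O2 (30% aq.), NaOH, MeOH, 0 °C
Reagents that add atoms: hydrogen peroxide OO
Why: Weitz–Scheffer epoxidation of the enone, with hydroperoxide adding anti to the isopropenyl group, should place the epoxide oxygen trans to isopropenyl and so fix the tertiary C–O stereocenter.

Step 10
Reactants: 15 (1S,4S,6S)-1-methyl-4-(prop-1-en-2-yl)-7-oxabicyclo[4.1.0]heptan-2-one
Product: 16 (1S,4S)-1-methyl-4-(prop-1-en-2-yl)cyclohexane-1,2-diol (both C2 epimers)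
Conditions: LiEt3BH (3 equiv), THF, 0 to 25 °C; aq. NH4Cl
Reagents that add atoms: none
Why: The hydride should reduce the ketone and open the epoxide by SN2 attack at the less substituted carbon, leaving the tertiary C–O bond untouched; the carbinol epimer mixture is irrelevant because step 11 oxidises it.

Step 11
Reactants: 16 (1S,4S)-1-methyl-4-(prop-1-en-2-yl)cyclohexane-1,2-diol (both C2 epimers)
Product: 17 (2S,5S)-2-hydroxy-2-methyl-5-(prop-1-en-2-yl)cyclohexan-1-one
Conditions: Dess–Martin periodinane, CH2Cl2, 0 to 25 °C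
Reagents that add atoms: none
Why: Dess–Martin oxidation of the secondary alcohol of the 1,2-diol should give the α-hydroxy ketone with the tertiary carbinol unchanged.

Step 12
Reactants: 17 (2S,5S)-2-hydroxy-2-methyl-5-(prop-1-en-2-yl)cyclohexan-1-one; 13 {[(1S,2R,4R)-2-bromo-4-(3-bromoprop-1-en-2-yl)-1-methylcyclohexyl]oxy}triethylsilane
Product: 18 (2S,5S,6R)-6-{2-[(1R,3R,4S)-3-bromo-4-methyl-4-(triethylsilyloxy)cyclohexyl]prop-2-en-1-yl}-2-hydroxy-2-methyl-5-(prop-1-en-2-yl)cyclohexan-1-one
Conditions: LiN(iPr)2 (2.1 equiv), THF, −78 to −20 °C; then 13, DMPU, −78 to −20 °C; aq. NH4Cl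
Reagents that add atoms: none
Why: SN2 alkylation of the alkoxide–enolate dianion (only one enolisable α-position) by the allylic bromide joins the two halves trans to the adjacent isopropenyl group, which is also the thermodynamic arrangement at this centre, while the hindered secondary ring bromide should not compete.

Step 13
Reactants: 18 (2S,5S,6R)-6-{2-[(1R,3R,4S)-3-bromo-4-methyl-4-(triethylsilyloxy)cyclohexyl]prop-2-en-1-yl}-2-hydroxy-2-methyl-5-(prop-1-en-2-yl)cyclohexan-1-one
Product: 19 (1S,2S,3R,4S)-3-{2-[(1R,3R,4S)-3-bromo-4-methyl-4-(triethylsilyloxy)cyclohexyl]prop-2-en-1-yl}-1-methyl-4-(prop-1-en-2-yl)cyclohexane-1,2-diol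
Conditions: NaBH(OAc)3, AcOH, MeCN, −20 to 0 °C
Reagents that add atoms: none
Why: Hydroxyl-directed triacetoxyborohydride reduction (Evans–Saksena type) delivers hydride from the face of the tertiary hydroxyl and should give the trans-1,2-diol with the new secondary OH equatorial.

Step 14
Reactants: 19 (1S,2S,3R,4S)-3-{2-[(1R,3R,4S)-3-bromo-4-methyl-4-(triethylsilyloxy)cyclohexyl]prop-2-en-1-yl}-1-methyl-4-(prop-1-en-2-yl)cyclohexane-1,2-diol
Product: 20 (1S,2S,3R,4S)-3-{2-[(1R,3R,4S)-3-bromo-4-hydroxy-4-methylcyclohexyl]prop-2-en-1-yl}-1-methyl-4-(prop-1-en-2-yl)cyclohexane-1,2-diol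
Conditions: HF·pyridine, THF, 0 to 25 °C
Reagents that add atoms: none
Why: Fluoride-mediated cleavage of the tertiary silyl ether should release the target without touching any stereocenter, the cis-bromohydrin being unable to close to an epoxide.

**Compound list**
1 | di-tert-butyl pentanedioate | CC(C)(C)OC(=O)CCCC(=O)OC(C)(C)C | starting material
2 | methyl acrylate | C=CC(=O)OC | starting material
3 | 1,3-di-tert-butyl 5-methyl pentane-1,3,5-tricarboxylate (lithium enolate in the flask) | COC(=O)CCC(CCC(=O)OC(C)(C)C)C(=O)OC(C)(C)C | intermediate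
4 | di-tert-butyl 4-oxocyclohexane-1,3-dicarboxylate | CC(C)(C)OC(=O)C1CCC(=O)C(C1)C(=O)OC(C)(C)C | intermediate
5 | methyl 4-oxocyclohexane-1-carboxylate | COC(=O)C1CCC(=O)CC1 | intermediate
6 | methyl (1S)-4-[(trimethylsilyl)oxy]cyclohex-3-ene-1-carboxylate | COC(=O)[C@H]1CCC(O[Si](C)(C)C)=CC1 | intermediate
7 | methyl (1S,3R)-3-bromo-4-oxocyclohexane-1-carboxylate | COC(=O)[C@H]1CCC(=O)[C@H](Br)C1 | intermediate
8 | bromomagnesium alkoxide of methyl (1S,3R,4S)-3-bromo-4-hydroxy-4-methylcyclohexane-1-carboxylate | COC(=O)[C@H]1CC[C@](C)(O[Mg]Br)[C@H](Br)C1 | intermediate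
9 | methyl (1S,3R,4S)-3-bromo-4-methyl-4-[(triethylsilyl)oxy]cyclohexane-1-carboxylate | COC(=O)[C@H]1CC[C@](C)(O[Si](CC)(CC)CC)[C@H](Br)C1 | intermediate
10 | methyl (1R,3R,4S)-3-bromo-4-methyl-4-[(triethylsilyl)oxy]cyclohexane-1-carboxylate | COC(=O)[C@@H]1CC[C@](C)(O[Si](CC)(CC)CC)[C@H](Br)C1 | intermediate
11 | 2-[(1R,3R,4S)-3-bromo-4-methyl-4-(triethylsilyloxy)cyclohexyl]-1,3-bis(trimethylsilyl)propan-2-ol | C[Si](C)(C)CC(O)(C[Si](C)(C)C)[C@@H]1CC[C@](C)(O[Si](CC)(CC)CC)[C@H](Br)C1 | intermediate
12 | {[(1S,2R,4R)-2-bromo-1-methyl-4-[3-(trimethylsilyl)prop-1-en-2-yl]cyclohexyl]oxy}triethylsilane | C=C(C[Si](C)(C)C)[C@@H]1CC[C@](C)(O[Si](CC)(CC)CC)[C@H](Br)C1 | intermediate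
13 | {[(1S,2R,4R)-2-bromo-4-(3-bromoprop-1-en-2-yl)-1-methylcyclohexyl]oxy}triethylsilane | C=C(CBr)[C@@H]1CC[C@](C)(O[Si](CC)(CC)CC)[C@H](Br)C1 | intermediate
14 | (S)-carvone | CC1=CC[C@@H](CC1=O)C(C)=C | starting material
15 | (1S,4S,6S)-1-methyl-4-(prop-1-en-2-yl)-7-oxabicyclo[4.1.0]heptan-2-one (epoxide oxygen trans to isopropenyl) | C1[C@@H](C(=C)C)C[C@@H]2O[C@]2(C)C1=O | intermediate
16 | (1S,4S)-1-methyl-4-(prop-1-en-2-yl)cyclohexane-1,2-diol (both C2 epimers) | C1[C@@H](C(=C)C)CC[C@](C)(O)C1O | intermediate
17 | (2S,5S)-2-hydroxy-2-methyl-5-(prop-1-en-2-yl)cyclohexan-1-one | C1[C@@H](C(=C)C)CC[C@](C)(O)C1=O | intermediate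
18 | (2S,5S,6R)-6-{2-[(1R,3R,4S)-3-bromo-4-methyl-4-(triethylsilyloxy)cyclohexyl]prop-2-en-1-yl}-2-hydroxy-2-methyl-5-(prop-1-en-2-yl)cyclohexan-1-one | C=C(C[C@@H]1[C@@H](C(=C)C)CC[C@](C)(O)C1=O)[C@@H]1CC[C@](C)(O[Si](CC)(CC)CC)[C@H](Br)C1 | intermediate
19 | (1S,2S,3R,4S)-3-{2-[(1R,3R,4S)-3-bromo-4-methyl-4-(triethylsilyloxy)cyclohexyl]prop-2-en-1-yl}-1-methyl-4-(prop-1-en-2-yl)cyclohexane-1,2-diol | C=C(C[C@@H]1[C@@H](C(=C)C)CC[C@](C)(O)[C@H]1O)[C@@H]1CC[C@](C)(O[Si](CC)(CC)CC)[C@H](Br)C1 | intermediate
20 | (1S,2S,3R,4S)-3-{2-[(1R,3R,4S)-3-bromo-4-hydroxy-4-methylcyclohexyl]prop-2-en-1-yl}-1-methyl-4-(prop-1-en-2-yl)cyclohexane-1,2-diol | C=C(C[C@@H]1[C@@H](C(=C)C)CC[C@](C)(O)[C@H]1O)[C@@H]1CC[C@](C)(O)[C@H](Br)C1 | target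

Total step count: 14. Longest linear sequence: 11 steps (steps 1–8, then 12–14).

**Steps most likely to fail**

Step 3. Enantiotopic-group selection may be eroded, or the base may deprotonate α to the ester. Fallback, setting out from 5: D-proline-catalysed α-aminoxylation with nitrosobenzene should give methyl (3S)-4-oxo-3-[(phenylamino)oxy]cyclohexane-1-carboxylate F1 (C1 epimers, of no consequence). N–O cleavage with Zn in AcOH gives methyl (3S)-3-hydroxy-4-oxocyclohexane-1-carboxylate F2. MsCl and Et3N give methyl (3S)-3-[(methylsulfonyl)oxy]-4-oxocyclohexane-1-carboxylate F3. LiBr in acetone displaces the sulfonate with inversion, giving the (3R)-bromo ketone as 7 together with its C1 epimer, methyl (1R,3R)-3-bromo-4-oxocyclohexane-1-carboxylate F4. Both converge on 10 through steps 5 and 6, so this fallback comes back to the route at 7.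

Step 1. The acrylate may add twice or oligomerise, and the enolate may fail to equilibrate to the acylating position. Fallback, setting out from 2: double Michael addition of dimethyl malonate to two equivalents of 2 (NaOMe, MeOH) gives tetramethyl pentane-1,3,3,5-tetracarboxylate F5. Dieckmann cyclisation with NaH in THF gives trimethyl 4-oxocyclohexane-1,1,3-tricarboxylate F6. Krapcho dealkoxycarbonylation (LiCl, wet DMSO, 150 °C) removes two ester groups and comes back to the route at 5.

Step 12. O-alkylation, proton transfer or slow reaction with the branched electrophile may keep the two halves from joining at carbon. Fallback, setting out from 17 and 13: deliberate O-allylation of the enolate (KN(SiMe3)2, 18-crown-6, THF/HMPA) gives the allyl enol ether 2-[(1R,3R,4S)-3-bromo-4-methyl-4-(triethylsilyloxy)cyclohexyl]prop-2-en-1-yl enol ether of 17 F7. Heating in toluene at 110 °C effects a Claisen rearrangement that forms the same C–C bond and the same 1,1-disubstituted alkene, with the new substituent trans to isopropenyl (also the thermodynamic outcome), and comes back to the route at 18.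

Further compounds
F1 | step 3 | methyl (3S)-4-oxo-3-[(phenylamino)oxy]cyclohexane-1-carboxylate | COC(=O)C1CCC(=O)[C@@H](ONc2ccccc2)C1
F2 | step 3 | methyl (3S)-3-hydroxy-4-oxocyclohexane-1-carboxylate | COC(=O)C1CCC(=O)[C@@H](O)C1
F3 | step 3 | methyl (3S)-3-[(methylsulfonyl)oxy]-4-oxocyclohexane-1-carboxylate | COC(=O)C1CCC(=O)[C@@H](OS(C)(=O)=O)C1
F4 | step 3 | methyl (1R,3R)-3-bromo-4-oxocyclohexane-1-carboxylate | COC(=O)[C@@H]1CCC(=O)[C@H](Br)C1
F5 | step 1 | tetramethyl pentane-1,3,3,5-tetracarboxylate | COC(=O)CCC(CCC(=O)OC)(C(=O)OC)C(=O)OC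
F6 | step 1 | trimethyl 4-oxocyclohexane-1,1,3-tricarboxylate | COC(=O)C1CC(C(=O)OC)(C(=O)OC)CCC1=O
F7 | step 12 | (3S,6S)-1-({2-[(1R,3R,4S)-3-bromo-4-methyl-4-(triethylsilyloxy)cyclohexyl]prop-2-en-1-yl}oxy)-6-hydroxy-6-methyl-3-(prop-1-en-2-yl)cyclohex-1-ene | C=C(COC1=C[C@@H](C(=C)C)CC[C@]1(C)O)[C@@H]1CC[C@](C)(O[Si](CC)(CC)CC)[C@H](Br)C1
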